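The route cuts the O1–C5 bond of the butyrolactone: C3, C4, C5 and the ring B benzyl arm on C4 map onto a prochiral 3-benzylcyclobutanone made from eugenol and dichloroketene. A catalytic asymmetric Baeyer–Villiger ring expansion inserts oxygen into one enantiotopic C(=O)–CH2 bond, so that the lactone ring, the O1–C5 bond and the (R) centre C4 arise in one operation. The precursor is 3-[3-methoxy-4-(triisopropylsilyloxy)benzyl]cyclobutanone, which carries a silyl ether so that ring B can later be unmasked beside benzyl ethers. Trans alkylation with an enantiopure dihydrobenzofuranylmethyl bromide and an erythro-selective aldol reaction then complete the target.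

Key step: step 4

Labels: lactone atoms O1, C2 (carbonyl), C3, C4, C5; glycerol carbons C7 (carbinol on ring A), C8 (aryloxy carbon), C9 (CH2OH); ring A = aryl on C7, ring B = aryl of the C4 benzyl arm, ring C = benzo ring of the dihydrobenzofuran, ring D = its 2-aryl group.

Assumption: the sense of induction of the chiral catalyst in step 8 is assigned by analogy with closely related substrates; if it proves opposite, the antipodal ligand (from (S)-tert-leucine) would be used with nothing else changed. In step 4 the ligand enantiomer that furnishes (R)-7 is the one used.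

Step 1
Reactants: 1 eugenol (4-allyl-2-methoxyphenol)
Product: 2 (4-allyl-2-methoxyphenoxy)triisopropylsilane
Conditions: TIPSCl, imidazole, DMF, rt
Reagents that add atoms: triisopropylsilyl chloride, CC(C)[Si](Cl)(C(C)C)C(C)C
Why: O-silylation of the phenol (silyl ether formation) is routine and gives an ether that should resist zinc, acetic acid, peracid and lithium amide yet fall to fluoride while benzyl ethers stay.

Step 2
Reactants: 2 (4-allyl-2-methoxyphenoxy)triisopropylsilane; 3 trichloroacetyl chloride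
Product: 4 2,2-dichloro-3-{[3-methoxy-4-(triisopropylsilyloxy)phenyl]methyl}cyclobutan-1-one (racemic)
Conditions: Zn–Cu couple, POCl3, Et2O, reflux
Reagents that add atoms: none
Why: Thermal [2+2] cycloaddition of dichloroketene, generated in the flask by zinc dechlorination of 3, to the terminal alkene; the ketene carbonyl carbon bonds to the CH2 terminus so the arylmethyl group ends at C3, and POCl3 ties up the zinc chloride.

Step 3
Reactants: 4 2,2-dichloro-3-{[3-methoxy-4-(triisopropylsilyloxy)phenyl]methyl}cyclobutan-1-one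
Product: 5 3-{[3-methoxy-4-(triisopropylsilyloxy)phenyl]methyl}cyclobutan-1-one
Conditions: Zn dust, AcOH, rt
Reagents that add atoms: none
Why: Reductive dehalogenation of the alpha,alpha-dichloroketone by zinc in acetic acid removes both chlorines through zinc enolates and leaves the achiral, prochiral 3-substituted cyclobutanone.

Step 4
Reactants: 5 3-{[3-methoxy-4-(triisopropylsilyloxy)phenyl]methyl}cyclobutan-1-one
Product: 7 (4R)-4-{[3-methoxy-4-(triisopropylsilyloxy)phenyl]methyl}oxolan-2-one, via Criegee adduct 6 (not isolated)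
Conditions: Sc(OTf)3 (5 mol%), C2-symmetric N,N'-dioxide ligand from the appropriate pipecolic acid enantiomer and 2,6-diisopropylaniline (6 mol%), m-CPBA (1.2 equiv), EtOAc, −20 °C
Reagents that add atoms: m-chloroperbenzoic acid, OOC(=O)c1cccc(Cl)c1
Why: m-CPBA adds to the scandium-activated carbonyl of 5 to give the peroxy hemiketal 6, in which only the ring C–C bond held anti to the O–O bond can shift, and that carbon moves from carbon to oxygen as 3-chlorobenzoate departs. The closest known reaction type is the catalytic asymmetric Baeyer–Villiger desymmetrisation of 3-substituted cyclobutanones with chiral N,N'-dioxide–Sc(OTf)3 complexes and m-CPBA. The five-membered lactone is not closed by a cyclisation but arises by ring expansion, a 1,2-shift within the ring that turns the four-membered ketone into the gamma-lactone and should be fast at low temperature because four-ring strain is lost. The new stereocentre C4 is set as R by the catalyst alone, whose ligand shell decides which of the two mirror-related CH2–C(=O) bonds migrates by reading the position of the C3 arylmethyl group. The step needs enantiotopic-group selectivity and chemoselectivity for the ketone over the electron-rich ring B; both candidate migrating carbons are CH2, so no regiochemical issue arises, the substrate has no other stereocentre to mismatch, and the strained ketone should react at −20 °C where arene oxidation by the peracid is negligible.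

Step 5
Reactants: 8 4-bromo-2-methoxyphenol
Product: 9 4-bromo-2-iodo-6-methoxyphenol
Conditions: NIS, TsOH·H2O (10 mol%), MeCN, 0 °C to rt
Reagents that add atoms: N-iodosuccinimide, O=C1CCC(=O)N1I
Why: Electrophilic aromatic iodination should go ortho to the free hydroxyl, the only strongly activated open position since the para position carries bromine.

Step 6
Reactants: 9 4-bromo-2-iodo-6-methoxyphenol; 10 [4-(benzyloxy)-3-methoxyphenyl]methanol
Product: 11 2-{[4-(benzyloxy)-3-methoxyphenyl]methoxy}-5-bromo-1-iodo-3-methoxybenzene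
Conditions: PPh3, DIAD, THF, 0 °C to rt
Reagents that add atoms: none
Why: Mitsunobu etherification of an acidic phenol with a primary benzylic alcohol installs in one step ring D together with the benzylic CH2 that becomes C2 of the dihydrobenzofuran.

Step 7
Reactants: 11 2-{[4-(benzyloxy)-3-methoxyphenyl]methoxy}-5-bromo-1-iodo-3-methoxybenzene; 12 ethyl diazoacetate
Product: 13 ethyl 2-(2-{[4-(benzyloxy)-3-methoxyphenyl]methoxy}-5-bromo-3-methoxyphenyl)-2-diazoacetate
Conditions: Pd(PPh3)4 (5 mol%), Ag2CO3 (0.5 equiv), Et3N, toluene, rt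
Reagents that add atoms: none
Why: Palladium-catalysed cross-coupling of an aryl iodide with the C–H bond of a diazoacetate (diazo group retained); zerovalent palladium inserts into C–I in preference to C–Br at room temperature.

Step 8
Reactants: 13 ethyl 2-(2-{[4-(benzyloxy)-3-methoxyphenyl]methoxy}-5-bromo-3-methoxyphenyl)-2-diazoacetate
Product: 14 ethyl (2S,3R)-2-[4-(benzyloxy)-3-methoxyphenyl]-5-bromo-7-methoxy-2,3-dihydro-1-benzofuran-3-carboxylate (cis)
Conditions: Rh2(R-PTTL)4 (dirhodium tetrakis[N-phthaloyl-(R)-tert-leucinate], 1 mol%), toluene, −60 °C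
Reagents that add atoms: none
Why: Intramolecular 1,5 C–H insertion of the dirhodium carbenoid into the benzylic C–H next to the ether oxygen forms the C2–C3 bond and the five-membered ring; the chiral carboxylate ligands select one enantiotopic benzylic hydrogen, setting C2 as S, and the concerted insertion delivers the cis ester.

Step 9
Reactants: 14 ethyl (2S,3R)-cis-2-[4-(benzyloxy)-3-methoxyphenyl]-5-bromo-7-methoxy-2,3-dihydro-1-benzofuran-3-carboxylate
Product: 15 ethyl (2S,3S)-2-[4-(benzyloxy)-3-methoxyphenyl]-5-bromo-7-methoxy-2,3-dihydro-1-benzofuran-3-carboxylate (trans)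
Conditions: NaOEt (0.2 equiv), EtOH, 0 °C to rt
Reagents that add atoms: none
Why: Base-mediated epimerisation at C3 through the ester enolate places the ester trans to the C2 aryl group under thermodynamic control; C2 should be untouched because the ring C–O bond lies in the nodal plane of the enolate and cannot eliminate.

Step 10
Reactants: 15 ethyl (2S,3S)-trans-2-[4-(benzyloxy)-3-methoxyphenyl]-5-bromo-7-methoxy-2,3-dihydro-1-benzofuran-3-carboxylate
Product: 16 {(2S,3R)-2-[4-(benzyloxy)-3-methoxyphenyl]-5-bromo-7-methoxy-2,3-dihydro-1-benzofuran-3-yl}methanol (trans)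
Conditions: LiBH4, THF, MeOH (1 equiv), 0 °C to rt
Reagents that add atoms: none
Why: Hydride reduction of the ester to the primary alcohol; LiBH4 leaves the aryl bromide and the benzyl ethers alone and touches no stereocentre (the C3 descriptor changes only through priorities).

Step 11
Reactants: 16 {(2S,3R)-2-[4-(benzyloxy)-3-methoxyphenyl]-5-bromo-7-methoxy-2,3-dihydro-1-benzofuran-3-yl}methanol
Product: 17 {[(2S,3R)-2-[4-(benzyloxy)-3-methoxyphenyl]-5-bromo-7-methoxy-2,3-dihydro-1-benzofuran-3-yl]methoxy}(tert-butyl)dimethylsilane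
Conditions: TBSCl, imidazole, CH2Cl2, rt
Reagents that add atoms: tert-butyldimethylsilyl chloride, CC(C)(C)[Si](C)(C)Cl
Why: Silyl ether formation masks the primary hydroxyl for the organolithium step and the later enolate alkylation.

Step 12
Reactants: 17 {[(2S,3R)-2-[4-(benzyloxy)-3-methoxyphenyl]-5-bromo-7-methoxy-2,3-dihydro-1-benzofuran-3-yl]methoxy}(tert-butyl)dimethylsilane
Product: 20 {(2S,3R)-2-[4-(benzyloxy)-3-methoxyphenyl]-3-{[(tert-butyldimethylsilyl)oxy]methyl}-7-methoxy-2,3-dihydro-1-benzofuran-5-yl}methanol, via aryllithium 18 (not isolated), via aldehyde 19 (not isolated)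
Conditions: n-BuLi, THF, −78 °C; DMF, −78 to 0 °C; then MeOH, NaBH4, 0 °C
Reagents that add atoms: N,N-dimethylformamide, CN(C)C=O
Why: Bromine–lithium exchange, formylation of the aryllithium with DMF (Bouveault reaction) and borohydride reduction in the same flask convert the aryl bromide into the benzylic alcohol; exchange at −78 °C should outrun any deprotonation.

Step 13
Reactants: 20 {(2S,3R)-2-[4-(benzyloxy)-3-methoxyphenyl]-3-{[(tert-butyldimethylsilyl)oxy]methyl}-7-methoxy-2,3-dihydro-1-benzofuran-5-yl}methanol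
Product: 21 {[(2S,3R)-2-[4-(benzyloxy)-3-methoxyphenyl]-5-(bromomethyl)-7-methoxy-2,3-dihydro-1-benzofuran-3-yl]methoxy}(tert-butyl)dimethylsilane
Conditions: CBr4, PPh3, CH2Cl2, 0 °C; used at once
Reagents that add atoms: carbon tetrabromide, BrC(Br)(Br)Br
Why: Appel bromination of the primary benzylic alcohol proceeds under neutral conditions that keep the silyl and benzyl ethers.

Step 14
Reactants: 22 (4S)-4-benzyl-1,3-oxazolidin-2-one; 23 bromoacetyl bromide
Product: 25 (4S)-4-benzyl-3-(bromoacetyl)-1,3-oxazolidin-2-one, via lithium salt 24 (not isolated)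
Conditions: n-BuLi, THF, −78 °C; then 23, −78 °C
Reagents that add atoms: none
Why: N-acylation of the lithiated oxazolidinone; the acyl bromide reacts far faster than the alkyl bromide.

Step 15
Reactants: 7 (4R)-4-{[3-methoxy-4-(triisopropylsilyloxy)phenyl]methyl}oxolan-2-one; 21 {[(2S,3R)-2-[4-(benzyloxy)-3-methoxyphenyl]-5-(bromomethyl)-7-methoxy-2,3-dihydro-1-benzofuran-3-yl]methoxy}(tert-butyl)dimethylsilane
Product: 27 (3R,4R)-3-({(2S,3R)-2-[4-(benzyloxy)-3-methoxyphenyl]-3-{[(tert-butyldimethylsilyl)oxy]methyl}-7-methoxy-2,3-dihydro-1-benzofuran-5-yl}methyl)-4-{[3-methoxy-4-(triisopropylsilyloxy)phenyl]methyl}oxolan-2-one, via lithium enolate 26 (not isolated)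
Conditions: LiN(SiMe3)2, THF, −78 °C; then 21, DMPU, −78 to −40 °C
Reagents that add atoms: none
Why: SN2 alkylation of the lactone lithium enolate with the benzylic bromide; the electrophile approaches C3 anti to the C4 arylmethyl group, which sets C3 as R and gives the trans-3,4-disubstituted lactone, the usual outcome for 4-benzylbutyrolactones.

Step 16
Reactants: 27 (3R,4R)-lactone bearing the ring B TIPS ether and the primary TBS ether
Product: 28 (3R,4R)-3-({(2S,3R)-2-[4-(benzyloxy)-3-methoxyphenyl]-3-(hydroxymethyl)-7-methoxy-2,3-dihydro-1-benzofuran-5-yl}methyl)-4-[(4-hydroxy-3-methoxyphenyl)methyl]oxolan-2-one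
Conditions: Bu4NF, AcOH, THF, 0 °C to rt
Reagents that add atoms: none
Why: Fluoride-mediated desilylation cleaves the aryl TIPS ether and the primary TBS ether while the benzyl ethers and the lactone are inert; acetic acid buffers the phenoxide.

Step 17
Reactants: 28 ring B phenol (3R,4R)-lactone; 25 (4S)-4-benzyl-3-(bromoacetyl)-1,3-oxazolidin-2-one
Product: 29 (4S)-4-benzyl-3-(aryloxyacetyl)-1,3-oxazolidin-2-one in which the aryloxy group is the ring B oxygen of 28
Conditions: K2CO3, acetone, rt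
Reagents that add atoms: none
Why: Williamson etherification: the ring B phenoxide displaces the primary alpha-bromide of the imide, and the far less acidic primary alcohol should not compete under carbonate.

Step 18
Reactants: 29 ring B aryloxyacetyl imide; 30 4-(benzyloxy)-3-methoxybenzaldehyde
Product: 33 (4S)-4-benzyl-3-[(2R,3R)-2-aryloxy-3-[4-(benzyloxy)-3-methoxyphenyl]-3-hydroxypropanoyl]-1,3-oxazolidin-2-one (aryloxy = ring B oxygen; anti adduct), via trimethylsilyl ether 31 (not isolated), via bis(trimethylsilyl) adduct 32 (not isolated)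
Conditions: MgCl2 (20 mol%), Et3N, TMSCl, EtOAc, 23 °C; then 1 M HCl, THF, 0 °C
Reagents that add atoms: none
Why: Magnesium halide-catalysed direct anti-aldol reaction of an N-acyloxazolidinone with an aromatic aldehyde (Evans anti-aldol); the chelated magnesium Z-enolate should be attacked on the face away from the benzyl group of the auxiliary through a boat transition state, setting C7 as R and C8 in the sense that reads 8S after reduction (the erythro pair), while TMSCl traps the aldolate for turnover and caps the primary alcohol in passing.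

Step 19
Reactants: 33 anti-aldol imide
Product: 34 ring A and ring D di-O-benzyl ether of the target (7R,8S; 3R,4R; 2S,3R)
Conditions: NaBH4, THF–H2O (4:1), 0 °C to rt
Reagents that add atoms: none
Why: Reductive cleavage of the N-acyloxazolidinone by borohydride gives the C9 primary alcohol and returns the auxiliary; the imide carbonyl is far more electrophilic than the gamma-lactone, which should survive, and no stereocentre is touched.

Step 20
Reactants: 34 di-O-benzyl ether of the target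
Product: 35 (3R,4R)-3-{[(2S,3R)-2-(4-hydroxy-3-methoxyphenyl)-3-(hydroxymethyl)-7-methoxy-2,3-dihydro-1-benzofuran-5-yl]methyl}-4-[(4-{[(1R,2S)-1,3-dihydroxy-1-(4-hydroxy-3-methoxyphenyl)propan-2-yl]oxy}-3-methoxyphenyl)methyl]oxolan-2-one (target)
Conditions: H2 (1 atm), 10% Pd/C, EtOAc–MeOH, rt
Reagents that add atoms: none
Why: Catalytic hydrogenolysis of the two aryl benzyl ethers, which should cleave much faster than the benzylic C7–OH or the benzylic ring C–O bond of the dihydrobenzofuran under neutral conditions at 1 atm.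

Compound list
1 | eugenol (4-allyl-2-methoxyphenol) | COc1cc(CC=C)ccc1O | starting material
2 | (4-allyl-2-methoxyphenoxy)triisopropylsilane | COc1cc(CC=C)ccc1O[Si](C(C)C)(C(C)C)C(C)C | intermediate
3 | trichloroacetyl chloride | O=C(Cl)C(Cl)(Cl)Cl | starting material
4 | 2,2-dichloro-3-{[3-methoxy-4-(triisopropylsilyloxy)phenyl]methyl}cyclobutan-1-one (racemic) | COc1cc(CC2CC(=O)C2(Cl)Cl)ccc1O[Si](C(C)C)(C(C)C)C(C)C | intermediate
5 | 3-{[3-methoxy-4-(triisopropylsilyloxy)phenyl]methyl}cyclobutan-1-one | COc1cc(CC2CC(=O)C2)ccc1O[Si](C(C)C)(C(C)C)C(C)C | intermediate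
6 | Criegee adduct of 5: 1-hydroxy-3-{[3-methoxy-4-(triisopropylsilyloxy)phenyl]methyl}cyclobutyl 3-chloroperbenzoate (not isolated) | COc1cc(CC2CC(O)(OOC(=O)c3cccc(Cl)c3)C2)ccc1O[Si](C(C)C)(C(C)C)C(C)C | intermediate
7 | (4R)-4-{[3-methoxy-4-(triisopropylsilyloxy)phenyl]methyl}oxolan-2-one | COc1cc(C[C@H]2COC(=O)C2)ccc1O[Si](C(C)C)(C(C)C)C(C)C | intermediate
8 | 4-bromo-2-methoxyphenol | COc1cc(Br)ccc1O | starting material
9 | 4-bromo-2-iodo-6-methoxyphenol | COc1cc(Br)cc(I)c1O | intermediate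
10 | [4-(benzyloxy)-3-methoxyphenyl]methanol | COc1cc(CO)ccc1OCc1ccccc1 | starting material
11 | 2-{[4-(benzyloxy)-3-methoxyphenyl]methoxy}-5-bromo-1-iodo-3-methoxybenzene | COc1cc(COc2c(I)cc(Br)cc2OC)ccc1OCc1ccccc1 | intermediate
12 | ethyl diazoacetate | CCOC(=O)C=[N+]=[N-] | starting material
13 | ethyl 2-(2-{[4-(benzyloxy)-3-methoxyphenyl]methoxy}-5-bromo-3-methoxyphenyl)-2-diazoacetate | CCOC(=O)C(=[N+]=[N-])c1cc(Br)cc(OC)c1OCc1ccc(OCc2ccccc2)c(OC)c1 | intermediate
14 | ethyl (2S,3R)-2-[4-(benzyloxy)-3-methoxyphenyl]-5-bromo-7-methoxy-2,3-dihydro-1-benzofuran-3-carboxylate (cis) | Brc1cc(OC)c2c(c1)[C@@H](C(=O)OCC)[C@@H](c1ccc(OCc3ccccc3)c(OC)c1)O2 | intermediate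
15 | ethyl (2S,3S)-2-[4-(benzyloxy)-3-methoxyphenyl]-5-bromo-7-methoxy-2,3-dihydro-1-benzofuran-3-carboxylate (trans) | Brc1cc(OC)c2c(c1)[C@H](C(=O)OCC)[C@@H](c1ccc(OCc3ccccc3)c(OC)c1)O2 | intermediate
16 | {(2S,3R)-2-[4-(benzyloxy)-3-methoxyphenyl]-5-bromo-7-methoxy-2,3-dihydro-1-benzofuran-3-yl}methanol (trans) | Brc1cc(OC)c2c(c1)[C@H](CO)[C@@H](c1ccc(OCc3ccccc3)c(OC)c1)O2 | intermediate
17 | {[(2S,3R)-2-[4-(benzyloxy)-3-methoxyphenyl]-5-bromo-7-methoxy-2,3-dihydro-1-benzofuran-3-yl]methoxy}(tert-butyl)dimethylsilane | Brc1cc(OC)c2c(c1)[C@H](CO[Si](C)(C)C(C)(C)C)[C@@H](c1ccc(OCc3ccccc3)c(OC)c1)O2 | intermediate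
18 | 5-lithio derivative of 17 (not isolated) | [Li]c1cc(OC)c2c(c1)[C@H](CO[Si](C)(C)C(C)(C)C)[C@@H](c1ccc(OCc3ccccc3)c(OC)c1)O2 | intermediate
19 | (2S,3R)-2-[4-(benzyloxy)-3-methoxyphenyl]-3-{[(tert-butyldimethylsilyl)oxy]methyl}-7-methoxy-2,3-dihydro-1-benzofuran-5-carbaldehyde (not isolated) | O=Cc1cc(OC)c2c(c1)[C@H](CO[Si](C)(C)C(C)(C)C)[C@@H](c1ccc(OCc3ccccc3)c(OC)c1)O2 | intermediate
20 | {(2S,3R)-2-[4-(benzyloxy)-3-methoxyphenyl]-3-{[(tert-butyldimethylsilyl)oxy]methyl}-7-methoxy-2,3-dihydro-1-benzofuran-5-yl}methanol | OCc1cc(OC)c2c(c1)[C@H](CO[Si](C)(C)C(C)(C)C)[C@@H](c1ccc(OCc3ccccc3)c(OC)c1)O2 | intermediate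
21 | {[(2S,3R)-2-[4-(benzyloxy)-3-methoxyphenyl]-5-(bromomethyl)-7-methoxy-2,3-dihydro-1-benzofuran-3-yl]methoxy}(tert-butyl)dimethylsilane | BrCc1cc(OC)c2c(c1)[C@H](CO[Si](C)(C)C(C)(C)C)[C@@H](c1ccc(OCc3ccccc3)c(OC)c1)O2 | intermediate
22 | (4S)-4-benzyl-1,3-oxazolidin-2-one | O=C1N[C@@H](Cc2ccccc2)CO1 | starting material
23 | bromoacetyl bromide | O=C(Br)CBr | starting material
24 | N-lithio-(4S)-4-benzyl-1,3-oxazolidin-2-one (not isolated) | [Li]N1[C@@H](Cc2ccccc2)COC1=O | intermediate
25 | (4S)-4-benzyl-3-(bromoacetyl)-1,3-oxazolidin-2-one | O=C(CBr)N1[C@@H](Cc2ccccc2)COC1=O | intermediate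
26 | lithium enolate of 7 (not isolated) | COc1cc(C[C@H]2COC(O[Li])=C2)ccc1O[Si](C(C)C)(C(C)C)C(C)C | intermediate
27 | (3R,4R)-3-({(2S,3R)-2-[4-(benzyloxy)-3-methoxyphenyl]-3-{[(tert-butyldimethylsilyl)oxy]methyl}-7-methoxy-2,3-dihydro-1-benzofuran-5-yl}methyl)-4-{[3-methoxy-4-(triisopropylsilyloxy)phenyl]methyl}oxolan-2-one | COc1cc(C[C@H]2COC(=O)[C@@H]2Cc2cc(OC)c3c(c2)[C@H](CO[Si](C)(C)C(C)(C)C)[C@@H](c2ccc(OCc4ccccc4)c(OC)c2)O3)ccc1O[Si](C(C)C)(C(C)C)C(C)C | intermediate
28 | (3R,4R)-3-({(2S,3R)-2-[4-(benzyloxy)-3-methoxyphenyl]-3-(hydroxymethyl)-7-methoxy-2,3-dihydro-1-benzofuran-5-yl}methyl)-4-[(4-hydroxy-3-methoxyphenyl)methyl]oxolan-2-one | COc1cc(C[C@H]2COC(=O)[C@@H]2Cc2cc(OC)c3c(c2)[C@H](CO)[C@@H](c2ccc(OCc4ccccc4)c(OC)c2)O3)ccc1O | intermediate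
29 | (4S)-4-benzyl-3-(aryloxyacetyl)-1,3-oxazolidin-2-one, aryloxy = ring B oxygen of 28 | COc1cc(C[C@H]2COC(=O)[C@@H]2Cc2cc(OC)c3c(c2)[C@H](CO)[C@@H](c2ccc(OCc4ccccc4)c(OC)c2)O3)ccc1OCC(=O)N1[C@@H](Cc2ccccc2)COC1=O | intermediate
30 | 4-(benzyloxy)-3-methoxybenzaldehyde | COc1cc(C=O)ccc1OCc1ccccc1 | starting material
31 | trimethylsilyl ether of 29 at the dihydrobenzofuran CH2OH (not isolated) | COc1cc(C[C@H]2COC(=O)[C@@H]2Cc2cc(OC)c3c(c2)[C@H](CO[Si](C)(C)C)[C@@H](c2ccc(OCc4ccccc4)c(OC)c2)O3)ccc1OCC(=O)N1[C@@H](Cc2ccccc2)COC1=O | intermediate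
32 | bis(trimethylsilyl) ether of 33 at C7–O and the dihydrobenzofuran CH2O (not isolated) | COc1cc([C@@H](O[Si](C)(C)C)[C@H](C(=O)N2[C@@H](Cc3ccccc3)COC2=O)Oc2ccc(C[C@H]3COC(=O)[C@@H]3Cc3cc(OC)c4c(c3)[C@H](CO[Si](C)(C)C)[C@@H](c3ccc(OCc5ccccc5)c(OC)c3)O4)cc2OC)ccc1OCc1ccccc1 | intermediate
33 | (4S)-4-benzyl-3-[(2R,3R)-2-aryloxy-3-[4-(benzyloxy)-3-methoxyphenyl]-3-hydroxypropanoyl]-1,3-oxazolidin-2-one, aryloxy = ring B oxygen (anti adduct) | COc1cc([C@@H](O)[C@H](C(=O)N2[C@@H](Cc3ccccc3)COC2=O)Oc2ccc(C[C@H]3COC(=O)[C@@H]3Cc3cc(OC)c4c(c3)[C@H](CO)[C@@H](c3ccc(OCc5ccccc5)c(OC)c3)O4)cc2OC)ccc1OCc1ccccc1 | intermediate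
34 | ring A and ring D di-O-benzyl ether of the target (7R,8S; 3R,4R; 2S,3R) | COc1cc([C@@H](O)[C@H](CO)Oc2ccc(C[C@H]3COC(=O)[C@@H]3Cc3cc(OC)c4c(c3)[C@H](CO)[C@@H](c3ccc(OCc5ccccc5)c(OC)c3)O4)cc2OC)ccc1OCc1ccccc1 | intermediate
35 | (3R,4R)-3-{[(2S,3R)-2-(4-hydroxy-3-methoxyphenyl)-3-(hydroxymethyl)-7-methoxy-2,3-dihydro-1-benzofuran-5-yl]methyl}-4-[(4-{[(1R,2S)-1,3-dihydroxy-1-(4-hydroxy-3-methoxyphenyl)propan-2-yl]oxy}-3-methoxyphenyl)methyl]oxolan-2-one | COc1cc([C@@H](O)[C@H](CO)Oc2ccc(C[C@H]3COC(=O)[C@@H]3Cc3cc(OC)c4c(c3)[C@H](CO)[C@@H](c3ccc(O)c(OC)c3)O4)cc2OC)ccc1O | target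

Total step count: 20 steps (lactone arm 4, dihydrobenzofuran arm 9, auxiliary reagent 1, union and endgame 6).
Longest linear sequence: 15 steps (steps 5 to 13, then 15 to 20).

Steps most likely to fail

Step 4. The catalyst may discriminate poorly between the two enantiotopic methylene groups, because the only differentiating group sits on a flexible CH2 remote from the carbonyl, so the lactone may form with insufficient enantiomeric purity. Fallback, from 5 back to 7: enantioselective deprotonation with the chiral base LiN[(S)-CH(CH3)Ph]2 in the presence of TMSCl (THF, −100 °C) desymmetrises the ketone as (3R)-3-{[3-methoxy-4-(triisopropylsilyloxy)phenyl]methyl}-1-(trimethylsilyloxy)cyclobut-1-ene F1 (sense of the base by analogy). Ozonolysis (O3, CH2Cl2–MeOH, −78 °C, then Me2S) cleaves the enol ether double bond to the aldehyde acid F2, NaBH4 reduces the aldehyde to the hydroxy acid F3, and 1 M HCl closes F3 to 7. Oxygen insertion is thus replaced by enolisation and oxidative C=C cleavage, which is known for 3-benzylcyclobutanones.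

Step 8. The carbenoid may select weakly between the two enantiotopic benzylic hydrogens, or be diverted into oxonium ylide formation at the flanked ether oxygen. Fallback, from 9 back to 16 (bypassing steps 6 to 10 and all carbene chemistry): MOMCl and iPr2NEt give 5-bromo-1-iodo-3-methoxy-2-(methoxymethoxy)benzene F4. Palladium-catalysed coupling at the C–I bond with the Reformatsky reagent BrZnCH2CO2Et (Pd2(dba)3, XPhos, THF) gives the arylacetate F5, and LiOH gives the acid F6. Mixed anhydride formation (PivCl, Et3N) and reaction with the lithium salt of 22 give the imide F7. An Evans syn-aldol reaction (Bu2BOTf, iPr2NEt, CH2Cl2, −78 to 0 °C) with 30 gives the syn adduct F8, which fixes the future C3. LiBH4 gives the diol F9, and TFA in CH2Cl2 at 0 °C removes the MOM group and closes the ring through the benzylic cation, trans to the C3 substituent, to give 16.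

Step 18. Anti selectivity may erode through reversible aldol addition before silylation, or through competing coordination of magnesium by the aryloxy oxygen, giving erythro/threo mixtures. Fallback, from 28 back to 34: 28 is alkylated (K2CO3, acetone) with (4R)-4-benzyl-3-(bromoacetyl)-1,3-oxazolidin-2-one F10, made as in step 14 from the (R)-oxazolidinone, to give the imide F11. Its dibutylboron enolate (Bu2BOTf, iPr2NEt, CH2Cl2, −78 to 0 °C, one extra equivalent for the free alcohol) adds to 30 through a Zimmerman–Traxler chair to give the syn adduct F12, with C8 correct and C7 epimeric. Mitsunobu inversion at C7 with 4-nitrobenzoic acid (PPh3, DIAD), which also esterifies the primary alcohol, gives the bis(4-nitrobenzoate) F13. NaBH4 in THF–H2O cleaves the auxiliary to the primary alcohol F14, and K2CO3 in MeOH removes both nitrobenzoates to reach 34.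

Further compounds
F1 | step 4 | (3R)-3-{[3-methoxy-4-(triisopropylsilyloxy)phenyl]methyl}-1-(trimethylsilyloxy)cyclobut-1-ene | COc1cc(C[C@H]2C=C(O[Si](C)(C)C)C2)ccc1O[Si](C(C)C)(C(C)C)C(C)C
F2 | step 4 | (3R)-3-formyl-4-[3-methoxy-4-(triisopropylsilyloxy)phenyl]butanoic acid | COc1cc(C[C@H](CC(O)=O)C=O)ccc1O[Si](C(C)C)(C(C)C)C(C)C
F3 | step 4 | (3R)-3-(hydroxymethyl)-4-[3-methoxy-4-(triisopropylsilyloxy)phenyl]butanoic acid | COc1cc(C[C@H](CC(O)=O)CO)ccc1O[Si](C(C)C)(C(C)C)C(C)C
F4 | step 8 | 5-bromo-1-iodo-3-methoxy-2-(methoxymethoxy)benzene | COCOc1c(I)cc(Br)cc1OC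
F5 | step 8 | ethyl 2-[5-bromo-3-methoxy-2-(methoxymethoxy)phenyl]acetate | CCOC(=O)Cc1cc(Br)cc(OC)c1OCOC
F6 | step 8 | 2-[5-bromo-3-methoxy-2-(methoxymethoxy)phenyl]acetic acid | OC(=O)Cc1cc(Br)cc(OC)c1OCOC
F7 | step 8 | (4S)-4-benzyl-3-{2-[5-bromo-3-methoxy-2-(methoxymethoxy)phenyl]acetyl}-1,3-oxazolidin-2-one | O=C(Cc1cc(Br)cc(OC)c1OCOC)N1[C@@H](Cc2ccccc2)COC1=O
F8 | step 8 | (4S)-4-benzyl-3-{(2S,3S)-3-[4-(benzyloxy)-3-methoxyphenyl]-2-[5-bromo-3-methoxy-2-(methoxymethoxy)phenyl]-3-hydroxypropanoyl}-1,3-oxazolidin-2-one | O=C(N1[C@@H](Cc2ccccc2)COC1=O)[C@@H](c1cc(Br)cc(OC)c1OCOC)[C@H](O)c1ccc(OCc2ccccc2)c(OC)c1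
F9 | step 8 | (1S,2R)-1-[4-(benzyloxy)-3-methoxyphenyl]-2-[5-bromo-3-methoxy-2-(methoxymethoxy)phenyl]propane-1,3-diol | OC[C@@H](c1cc(Br)cc(OC)c1OCOC)[C@H](O)c1ccc(OCc2ccccc2)c(OC)c1
F10 | step 18 | (4R)-4-benzyl-3-(bromoacetyl)-1,3-oxazolidin-2-one | O=C(CBr)N1[C@H](Cc2ccccc2)COC1=O
F11 | step 18 | (4R)-4-benzyl-3-(aryloxyacetyl)-1,3-oxazolidin-2-one, aryloxy = ring B oxygen of 28 | COc1cc(C[C@H]2COC(=O)[C@@H]2Cc2cc(OC)c3c(c2)[C@H](CO)[C@@H](c2ccc(OCc4ccccc4)c(OC)c2)O3)ccc1OCC(=O)N1[C@H](Cc2ccccc2)COC1=O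
F12 | step 18 | (4R)-4-benzyl-3-[(2R,3S)-2-aryloxy-3-[4-(benzyloxy)-3-methoxyphenyl]-3-hydroxypropanoyl]-1,3-oxazolidin-2-one (syn adduct) | COc1cc([C@H](O)[C@H](C(=O)N2[C@H](Cc3ccccc3)COC2=O)Oc2ccc(C[C@H]3COC(=O)[C@@H]3Cc3cc(OC)c4c(c3)[C@H](CO)[C@@H](c3ccc(OCc5ccccc5)c(OC)c3)O4)cc2OC)ccc1OCc1ccccc1
F13 | step 18 | bis(4-nitrobenzoate) of the C7-inverted adduct (esters at C7–O and at the dihydrobenzofuran CH2O; acyl chain 2R,3R) | COc1cc([C@@H](OC(=O)c2ccc(cc2)[N+](=O)[O-])[C@H](C(=O)N2[C@H](Cc3ccccc3)COC2=O)Oc2ccc(C[C@H]3COC(=O)[C@@H]3Cc3cc(OC)c4c(c3)[C@H](COC(=O)c5ccc(cc5)[N+](=O)[O-])[C@@H](c3ccc(OCc5ccccc5)c(OC)c3)O4)cc2OC)ccc1OCc1ccccc1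
F14 | step 18 | bis(4-nitrobenzoate) of 34 (esters at C7–O and at the dihydrobenzofuran CH2O; C9–OH free) | COc1cc([C@@H](OC(=O)c2ccc(cc2)[N+](=O)[O-])[C@H](CO)Oc2ccc(C[C@H]3COC(=O)[C@@H]3Cc3cc(OC)c4c(c3)[C@H](COC(=O)c5ccc(cc5)[N+](=O)[O-])[C@@H](c3ccc(OCc5ccccc5)c(OC)c3)O4)cc2OC)ccc1OCc1ccccc1
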